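**Strategy.** The C40 skeleton is cut at the C11=C12 and C11′=C12′ double bonds into a hydroxylated acetylenic C15 phosphonium salt, the C10 dialdehyde and an ε-ring C15 phosphonium salt from (R)-α-ionone. Everything rests on the C3 carbinol of ring A (the hydroxylated cyclohexene), which lies between the C2 and C4 methylenes with no neighbouring handle. The key step sets it by enzymatic reduction of one carbonyl of a cyclohexane-1,4-dione, (6R)-levodione: a ketoreductase picks the open carbonyl over the one flanked by the quaternary carbon and delivers hydride to a single face. The remaining hindered ketone, enolisable on one side only, later becomes the C5=C6 alkene carrying the alkyne.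

Key step: step 2

Remarks on the chemistry:
- Carotenoid numbering is used for the target. The descriptors (3R,6′R) of the target, 6R of the dione and 4R,6R of the hydroxy ketone were re-derived from the SMILES and are consistent with one another; no structure needed correction.
- The carbinol keeps the descriptor R from 3 to 19, because the CH2 on the gem-dimethyl side outranks the other CH2 throughout.
- The methyl-bearing stereocentre of 3 is erased on purpose in step 4, so only the carbinol configuration has to persist.
- Both enzymes are assumed to be available as recombinant preparations.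
- Steps 6–11 are meant to run under argon with exclusion of light.

**Route**

Step 1
Reactants: 1 ketoisophorone (2,6,6-trimethylcyclohex-2-ene-1,4-dione)
Product: 2 (6R)-levodione [(6R)-2,2,6-trimethylcyclohexane-1,4-dione]
Conditions: OYE2 (old yellow enzyme of Saccharomyces cerevisiae), NADP+ (cat.), glucose dehydrogenase, D-glucose, KH2PO4/K2HPO4 buffer pH 6.5, 30 °C; prompt extraction with MTBE
Reagents that add atoms: none
Why: Ene-reductase reduction in which reduced flavin delivers hydride and an active-site tyrosine delivers a proton anti across the ring C=C bond activated by the two carbonyls, the binding mode exposing one face so that the methyl-bearing carbon should become 6R; slightly acidic pH and quick extraction limit epimerisation of this α-stereocentre.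

Step 2
Reactants: 2 (6R)-levodione
Product: 3 (4R,6R)-actinol [(4R,6R)-4-hydroxy-2,2,6-trimethylcyclohexan-1-one]
Conditions: levodione reductase (Corynebacterium aquaticum, recombinant), NAD+ (cat.), glucose dehydrogenase, D-glucose, KH2PO4/K2HPO4 buffer pH 7.0, 30 °C
Reagents that add atoms: none
Why: NADH passes hydride from its C4 to one face of the C4 carbonyl of 2 while the tyrosine of the Ser–Tyr–Lys triad protonates the oxygen, so only the C4–H bond is formed and no ring is closed. The reaction type is a short-chain dehydrogenase (ketoreductase) carbonyl reduction with cofactor recycling by glucose dehydrogenase, the enzymatic counterpart of a catalyst-controlled asymmetric ketone reduction. The new stereocentre C4 (C3 of ring A in the target) should be set as R by the enzyme pocket, which matters because this carbinol sits between two methylenes and is hard to set cleanly with a small achiral reagent. The step needs site selectivity between two ketones and facial selectivity at the reacting one; the substrate secures the first because the C1 carbonyl is buttressed by the quaternary C2 and the methyl-bearing C6, and the (6R) methyl group gives the matched fit in the active site. Running the reduction sequentially on extracted 2 at neutral pH keeps the reductase away from 1 and limits epimerisation at C6 before hydride transfer.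

Step 3
Reactants: 3 (4R,6R)-actinol
Product: 4 (4R,6R)-4-[(tert-butyldimethylsilyl)oxy]-2,2,6-trimethylcyclohexan-1-one
Conditions: TBSCl, imidazole, DMF, rt
Reagents that add atoms: tert-butyldimethylsilyl chloride, CC(C)(C)[Si](C)(C)Cl
Why: Imidazole-mediated silyl ether formation at the only hydroxyl leaves the carbinol configuration untouched and installs a group that should withstand LiN(i-Pr)2, the palladium/copper/amine coupling, Appel conditions and NaOMe.

Step 4
Reactants: 4 (4R,6R)-4-[(tert-butyldimethylsilyl)oxy]-2,2,6-trimethylcyclohexan-1-one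
Product: 6 (4R)-4-[(tert-butyldimethylsilyl)oxy]-2,6,6-trimethylcyclohex-1-en-1-yl trifluoromethanesulfonate, via lithium enolate 5 (not isolated)
Conditions: LiN(i-Pr)2 (LDA, commercial solution), THF, −78 to 0 °C; then PhNTf2, −78 °C to rt; sat. NH4Cl
Reagents that add atoms: N-phenylbis(trifluoromethanesulfonimide), O=S(=O)(N(c1ccccc1)S(=O)(=O)C(F)(F)F)C(F)(F)F
Why: Enol triflate formation, in which deprotonation can occur only at the methyl-bearing α-carbon because the other α-carbon is quaternary, and O-sulfonylation of the enolate fixes the tetrasubstituted alkene that becomes C5=C6 of ring A; the silyloxy group is γ to the carbonyl, so no elimination path exists and the carbinol is unaffected.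

Step 5
Reactants: 6 (4R)-4-[(tert-butyldimethylsilyl)oxy]-2,6,6-trimethylcyclohex-1-en-1-yl trifluoromethanesulfonate; 7 (E)-3-methylpent-2-en-4-yn-1-ol
Product: 8 (2E)-5-[(4R)-4-[(tert-butyldimethylsilyl)oxy]-2,6,6-trimethylcyclohex-1-en-1-yl]-3-methylpent-2-en-4-yn-1-ol
Conditions: Pd(PPh3)4 (cat.), CuI (cat.), i-Pr2NH, degassed DMF, rt
Reagents that add atoms: none
Why: Sonogashira coupling, in which zerovalent palladium inserts into the C–OTf bond, the copper acetylide of 7 transmetalates and reductive elimination forms the C6–C7 bond; the E alkene and the free primary alcohol of 7 are spectators.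

Step 6
Reactants: 8 (2E)-5-[(4R)-4-[(tert-butyldimethylsilyl)oxy]-2,6,6-trimethylcyclohex-1-en-1-yl]-3-methylpent-2-en-4-yn-1-ol
Product: 10 {(2E)-5-[(4R)-4-[(tert-butyldimethylsilyl)oxy]-2,6,6-trimethylcyclohex-1-en-1-yl]-3-methylpent-2-en-4-yn-1-yl}triphenylphosphonium bromide, via allylic bromide 9 (not isolated)
Conditions: CBr4, PPh3, CH2Cl2, 0 °C; then further PPh3, rt; trituration with Et2O/EtOAc
Reagents that add atoms: triphenylphosphine, c1ccc(cc1)P(c1ccccc1)c1ccccc1; tetrabromomethane, BrC(Br)(Br)Br
Why: Appel bromination of the primary allylic alcohol (SN2 on the alkoxyphosphonium ion) followed by SN2 quaternisation of PPh3, neither stage passing through an allyl cation, so the 9E alkene next to the alkyne should keep its geometry and the neutral medium should leave the TBS ether intact.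

Step 7
Reactants: 10 {(2E)-5-[(4R)-4-[(tert-butyldimethylsilyl)oxy]-2,6,6-trimethylcyclohex-1-en-1-yl]-3-methylpent-2-en-4-yn-1-yl}triphenylphosphonium bromide; 11 (2E,4E,6E)-2,7-dimethylocta-2,4,6-trienedial (C10 dialdehyde)
Product: 13 (2E,4E,6E,8E,10E)-13-[(4R)-4-[(tert-butyldimethylsilyl)oxy]-2,6,6-trimethylcyclohex-1-en-1-yl]-2,7,11-trimethyltrideca-2,4,6,8,10-pentaen-12-ynal, via phosphorus ylide 12 (not isolated)
Conditions: 11 (3 equiv), CH2Cl2, 0 °C; NaOMe in MeOH added slowly; chromatography (excess 11 recovered)
Reagents that add atoms: none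
Why: Wittig olefination by a semi-stabilised allylic ylide forms C11=C12, and because the first condensation removes the mutual vinylogous activation of the two formyl groups the product is less electrophilic than 11, so with 11 in excess mono-olefination should dominate; the E isomer at the new bond is expected to prevail and any 11Z isomer is removed by chromatography.

Step 8
Reactants: 14 (R)-α-ionone [(3E)-4-[(1R)-2,6,6-trimethylcyclohex-2-en-1-yl]but-3-en-2-one]
Product: 15 (4E)-3-methyl-5-[(1R)-2,6,6-trimethylcyclohex-2-en-1-yl]penta-1,4-dien-3-ol (both C3 epimers)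
Conditions: CH2=CHMgBr, THF, −20 to 0 °C; sat. NH4Cl
Reagents that add atoms: vinylmagnesium bromide, C=C[Mg]Br
Why: Grignard 1,2-addition to the enone carbonyl; the new carbinol centre is formed without control and is irrelevant because it becomes sp2 in step 9, while the ring stereocentre (C6′ of the target) is not touched.

Step 9
Reactants: 15 (4E)-3-methyl-5-[(1R)-2,6,6-trimethylcyclohex-2-en-1-yl]penta-1,4-dien-3-ol
Product: 16 {(2E,4E)-3-methyl-5-[(1R)-2,6,6-trimethylcyclohex-2-en-1-yl]penta-2,4-dien-1-yl}triphenylphosphonium bromide
Conditions: PPh3·HBr, MeOH, rt; crystallisation from EtOAc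
Reagents that add atoms: triphenylphosphine hydrobromide, [Br-].c1ccc(cc1)[PH+](c1ccccc1)c1ccccc1
Why: Allylic substitution with transposition, in which HBr ionises the tertiary doubly allylic alcohol and PPh3 captures the pentadienyl cation at its unhindered terminus to give the conjugated primary salt; the E isomer at the new trisubstituted alkene should predominate and be enriched by crystallisation, and the ring stereocentre is kept because no bond to it is broken.

Step 10
Reactants: 16 {(2E,4E)-3-methyl-5-[(1R)-2,6,6-trimethylcyclohex-2-en-1-yl]penta-2,4-dien-1-yl}triphenylphosphonium bromide; 13 (2E,4E,6E,8E,10E)-13-[(4R)-4-[(tert-butyldimethylsilyl)oxy]-2,6,6-trimethylcyclohex-1-en-1-yl]-2,7,11-trimethyltrideca-2,4,6,8,10-pentaen-12-ynal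
Product: 18 (3R,6′R)-3-[(tert-butyldimethylsilyl)oxy]-7,8-didehydro-β,ε-carotene (all-E), via phosphorus ylide 17 (not isolated)
Conditions: 16 (1.3 equiv), NaOMe, CH2Cl2/MeOH, 0 °C to rt; then heptane, 60 °C, 1 h; chromatography and crystallisation
Reagents that add atoms: none
Why: Wittig olefination forms C11′=C12′; the carbon next to phosphorus is the only acidic site, so C6′ and the TBS ether should survive NaOMe, and gentle warming should convert the sterically hindered 11′Z isomer to the all-E polyene while iodine and light are avoided so that the 9E bond next to the alkyne is not equilibrated.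

Step 11
Reactants: 18 (3R,6′R)-3-[(tert-butyldimethylsilyl)oxy]-7,8-didehydro-β,ε-carotene
Product: 19 (3R,6′R)-7,8-didehydro-β,ε-caroten-3-ol (target, CNP0322200.1)
Conditions: Bu4NF, THF, 0 °C to rt; sat. NH4Cl
Reagents that add atoms: none
Why: Fluoride-induced desilylation driven by Si–F bond formation, which should leave the polyene, the enyne and the doubly allylic C6′–H untouched and retains the C3 configuration because the C–O bond is not broken.

**Compound list**

1 | ketoisophorone (2,6,6-trimethylcyclohex-2-ene-1,4-dione) | CC1=CC(=O)CC(C)(C)C1=O | starting material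
2 | (6R)-levodione, (6R)-2,2,6-trimethylcyclohexane-1,4-dione | C[C@@H]1CC(=O)CC(C)(C)C1=O | intermediate
3 | (4R,6R)-actinol, (4R,6R)-4-hydroxy-2,2,6-trimethylcyclohexan-1-one | C[C@@H]1C[C@@H](O)CC(C)(C)C1=O | intermediate
4 | (4R,6R)-4-[(tert-butyldimethylsilyl)oxy]-2,2,6-trimethylcyclohexan-1-one | C[C@@H]1C[C@@H](O[Si](C)(C)C(C)(C)C)CC(C)(C)C1=O | intermediate
5 | lithium (4R)-4-[(tert-butyldimethylsilyl)oxy]-2,6,6-trimethylcyclohex-1-en-1-olate (lithium enolate, not isolated) | [Li]OC1=C(C)C[C@@H](O[Si](C)(C)C(C)(C)C)CC1(C)C | intermediate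
6 | (4R)-4-[(tert-butyldimethylsilyl)oxy]-2,6,6-trimethylcyclohex-1-en-1-yl trifluoromethanesulfonate | FC(F)(F)S(=O)(=O)OC1=C(C)C[C@@H](O[Si](C)(C)C(C)(C)C)CC1(C)C | intermediate
7 | (E)-3-methylpent-2-en-4-yn-1-ol | C#C/C(C)=C/CO | starting material
8 | (2E)-5-[(4R)-4-[(tert-butyldimethylsilyl)oxy]-2,6,6-trimethylcyclohex-1-en-1-yl]-3-methylpent-2-en-4-yn-1-ol | OC/C=C(\C)C#CC1=C(C)C[C@@H](O[Si](C)(C)C(C)(C)C)CC1(C)C | intermediate
9 | primary allylic bromide of 8, (2E)-1-bromo-5-[(4R)-4-[(tert-butyldimethylsilyl)oxy]-2,6,6-trimethylcyclohex-1-en-1-yl]-3-methylpent-2-en-4-yne (not isolated) | BrC/C=C(\C)C#CC1=C(C)C[C@@H](O[Si](C)(C)C(C)(C)C)CC1(C)C | intermediate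
10 | {(2E)-5-[(4R)-4-[(tert-butyldimethylsilyl)oxy]-2,6,6-trimethylcyclohex-1-en-1-yl]-3-methylpent-2-en-4-yn-1-yl}triphenylphosphonium bromide | [Br-].c1ccccc1[P+](c1ccccc1)(c1ccccc1)C/C=C(\C)C#CC1=C(C)C[C@@H](O[Si](C)(C)C(C)(C)C)CC1(C)C | intermediate
11 | (2E,4E,6E)-2,7-dimethylocta-2,4,6-trienedial (C10 dialdehyde) | O=C/C(C)=C/C=C/C=C(C)/C=O | starting material
12 | triphenylphosphonium ylide of 10 (not isolated) | c1ccccc1P(c1ccccc1)(c1ccccc1)=C/C=C(\C)C#CC1=C(C)C[C@@H](O[Si](C)(C)C(C)(C)C)CC1(C)C | intermediate
13 | (2E,4E,6E,8E,10E)-13-[(4R)-4-[(tert-butyldimethylsilyl)oxy]-2,6,6-trimethylcyclohex-1-en-1-yl]-2,7,11-trimethyltrideca-2,4,6,8,10-pentaen-12-ynal (C25 aldehyde) | O=C/C(C)=C/C=C/C=C(C)/C=C/C=C(\C)C#CC1=C(C)C[C@@H](O[Si](C)(C)C(C)(C)C)CC1(C)C | intermediate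
14 | (R)-α-ionone, (3E)-4-[(1R)-2,6,6-trimethylcyclohex-2-en-1-yl]but-3-en-2-one | CC1=CCCC(C)(C)[C@H]1/C=C/C(C)=O | starting material
15 | (4E)-3-methyl-5-[(1R)-2,6,6-trimethylcyclohex-2-en-1-yl]penta-1,4-dien-3-ol (C3 epimers) | CC1=CCCC(C)(C)[C@H]1/C=C/C(C)(O)C=C | intermediate
16 | {(2E,4E)-3-methyl-5-[(1R)-2,6,6-trimethylcyclohex-2-en-1-yl]penta-2,4-dien-1-yl}triphenylphosphonium bromide | [Br-].CC1=CCCC(C)(C)[C@H]1/C=C/C(C)=C/C[P+](c1ccccc1)(c1ccccc1)c1ccccc1 | intermediate
17 | triphenylphosphonium ylide of 16 (not isolated) | CC1=CCCC(C)(C)[C@H]1/C=C/C(C)=C/C=P(c1ccccc1)(c1ccccc1)c1ccccc1 | intermediate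
18 | (3R,6′R)-3-[(tert-butyldimethylsilyl)oxy]-7,8-didehydro-β,ε-carotene (all-E) | CC1=CCCC(C)(C)[C@H]1/C=C/C(C)=C/C=C/C(C)=C/C=C/C=C(C)/C=C/C=C(\C)C#CC1=C(C)C[C@@H](O[Si](C)(C)C(C)(C)C)CC1(C)C | intermediate
19 | (3R,6′R)-7,8-didehydro-β,ε-caroten-3-ol (all-E), CNP0322200.1 | CC1=CCCC(C)(C)[C@H]1/C=C/C(C)=C/C=C/C(C)=C/C=C/C=C(C)/C=C/C=C(\C)C#CC1=C(C)C[C@@H](O)CC1(C)C | target

**Step count and risks**

Total step count: 11. Longest linear sequence: 9 steps (steps 1–7, 10 and 11); steps 8 and 9 form the convergent ε-ring branch.

Steps most likely to fail, in order of risk: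

Step 10. The new C11′=C12′ bond may form with poor E/Z selectivity, and the warming used to enrich the all-E isomer may begin to scramble the 9E bond beside the alkyne. The C40 polyene is also prone to oxidative and photochemical loss. The fallback replaces the Wittig reaction by a Horner–Wadsworth–Emmons reaction and sets out from 15. PBr3 (Et2O, −20 °C) should give, with allylic transposition, (2E,4E)-1-bromo-3-methyl-5-[(1R)-2,6,6-trimethylcyclohex-2-en-1-yl]penta-2,4-diene F1. Michaelis–Becker substitution with NaP(O)(OEt)2 in THF should then give diethyl {(2E,4E)-3-methyl-5-[(1R)-2,6,6-trimethylcyclohex-2-en-1-yl]penta-2,4-dien-1-yl}phosphonate F2. Deprotonation of F2 with NaN(SiMe3)2 (THF, −78 °C) and addition of aldehyde 13 should give 18 with the E-selective phosphate elimination typical of allylic phosphonate carbanions and without a heating period. The route is rejoined at 18.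

Step 7. The symmetric dialdehyde may be olefinated twice, which consumes the valuable salt 10 as the C40 bis-adduct, and an isomer mixture may form at C11=C12. The fallback moves the statistical event onto the cheap dialdehyde alone and sets out from 11. HC(OMe)3 (1 equiv) with catalytic pyridinium p-toluenesulfonate in MeOH at 0 °C should give, beside recyclable bis-acetal and unchanged 11, (2E,4E,6E)-8,8-dimethoxy-2,7-dimethylocta-2,4,6-trienal F3. Wittig reaction of F3 with the ylide from 10 (NaOMe, CH2Cl2/MeOH, 0 °C) can then only occur once and should give the dimethyl acetal of the C25 aldehyde F4. Brief hydrolysis (pyridinium p-toluenesulfonate, acetone/H2O, 0 °C), which the readily ionised vinylogous acetal should undergo without loss of the TBS ether, rejoins the route at 13.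

Step 2. A weak enzyme preparation may give incomplete conversion or some reduction at the hindered carbonyl, and epimerisation at C6 of 2 during a slow reaction would erode the diastereomeric purity of 3. The fallback replaces enzyme control by substrate control and sets out from 2. LiBH(s-Bu)3 (THF, −78 °C) should attack only the unhindered carbonyl, and from the equatorial direction, because the axial methyl group at C2 blocks the axial trajectory. This gives the axial alcohol trans to the C6 methyl group, that is 3, where the route is rejoined. In this variant the C3 configuration of the target depends wholly on the configurational purity of C6 in 2, so 2 would be reduced directly after extraction.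

**Further compounds**

F1 | step 10 | (2E,4E)-1-bromo-3-methyl-5-[(1R)-2,6,6-trimethylcyclohex-2-en-1-yl]penta-2,4-diene | CC1=CCCC(C)(C)[C@H]1/C=C/C(C)=C/CBr
F2 | step 10 | diethyl {(2E,4E)-3-methyl-5-[(1R)-2,6,6-trimethylcyclohex-2-en-1-yl]penta-2,4-dien-1-yl}phosphonate | CC1=CCCC(C)(C)[C@H]1/C=C/C(C)=C/CP(=O)(OCC)OCC
F3 | step 7 | (2E,4E,6E)-8,8-dimethoxy-2,7-dimethylocta-2,4,6-trienal | O=C/C(C)=C/C=C/C=C(C)/C(OC)OC
F4 | step 7 | dimethyl acetal of the C25 aldehyde 13, (4R)-1-[(3E,5E,7E,9E,11E)-13,13-dimethoxy-3,7,12-trimethyltrideca-3,5,7,9,11-pentaen-1-yn-1-yl]-4-[(tert-butyldimethylsilyl)oxy]-2,6,6-trimethylcyclohex-1-ene | COC(OC)/C(C)=C/C=C/C=C(C)/C=C/C=C(\C)C#CC1=C(C)C[C@@H](O[Si](C)(C)C(C)(C)C)CC1(C)C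
F0 | step 2 | none | none
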